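4 questions stand on maple, the flask followed so far, and the reckoning below rests on one balance of the nucleophile.

| setting | maple | ash | flask |
|---|---|---|---|
| electrophile | 0.20 M | 0.20 M | 0.20 M |
| nucleophile | 0.16 M | 0.16 M | 0.160 M |
| free base | 0.30 M | 0.30 M | 0.300 M |
| protic impurity | 0.10 M | 0.10 M | 0.100 M |
| temperature | 50 °C | 56 °C | 50 °C |
| remark | the very flask that is asked about, followed so far | run made earlier |  |
| time |  |  | 20 min |

| run | time / min | product / % |
|---|---|---|
| maple | 0.667 | 14.0 |
| maple | 2.00 | 33.0 |
| maple | 3.00 | 40.4 |
| maple | 5.00 | 52.5 |
| maple | 8.00 | 61.2 |
| maple | 10.0 | 64.0 |
| maple | 12.0 | 67.7 |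
| ash | 0.667 | 19.3 |
| ash | 2.00 | 38.9 |
| ash | 3.00 | 47.7 |
| ash | 5.00 | 57.7 |
| ash | 8.00 | 66.1 |
| ash | 10.0 | 70.4 |
| ash | 12.0 | 71.2 |

(each reading ± 0.5 percentage points)

- midnight: change nothing and wait 20 min more
- winter: at 20 min add free base, 100% of the amount charged, then wait 20 min
- summer: at 20 min take out 90% of the product then present, then wait 20 min
- noon: at 20 min add nucleophile, 100% of the amount charged, then wait 20 min
- dawn: at 20 min raise the temperature by 20 K, then wait 20 min

- product taken out counts as made
- steps that have been proposed: acid set free + free base <-> salt of the base; protic impurity + free base -> quenched reagent; nucleophile + acid set free <-> protonated nucleophile; electrophile + nucleophile -> acid set free + product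
- additions bring no volume worth counting

1. product, in percent of the electrophile first charged, at 20 min
2. which option adds most product ("none" when 2 percentage points or less is all one gets) (midnight / winter / summer / noon / dawn / none)
3. product present, with what was taken out counted in, in percent of the electrophile first charged, after winter
4. product present, with what was taken out counted in, in percent of the electrophile first charged, after summer

In maple each product formed uses up one nucleophile, and 0.160 M of nucleophile stands against 0.20 M of electrophile, so the nucleophile is the limiting reagent. After the protic impurity has taken its share, 0.200 M of free base remains, more than the 0.160 M of acid that the nucleophile can set free. The balance therefore needs no term for protonated nucleophile. The ceiling Y is the nucleophile charged divided by the electrophile charged: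

Y = 0.160 M / 0.20 M = 80.0%

A second way ignores the charges. The late readings of maple, drawn against one over time and run out to infinite time, give

Y′ = (67.7% × 12.0 min − 61.2% × 8.00 min) / (12.0 min − 8.00 min) = 80.7%

The scatter of this reading is about 1.8 percentage points. The two ways differ by 0.7 points, less than that scatter, and they come from different things, so Y is trusted.

For the pace, let E and N be the charges of electrophile and nucleophile and x the product concentration. A second-order law on the balance, with rate constant k, reads

ln[(E − x)N / ((N − x)E)] = k(E − N)t

The reading at 12.0 min gives k = 1.55 /M/min. The same law then gives 74.0% at 20 min and 78.6% after 20 min more.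

The last step, as written, has neither free base nor product on its left, so this reckoning puts winter and summer on that same 78.6%. Dawn can use the room under Y, 6 points. Noon lifts the ceiling to 100%, with the electrophile then limiting, and that room of 26 points is larger.

The forecast gives 73.5%, names noon, and puts winter at 78.5% and summer at 77.5%, holding that “base is sufficient and protonation of the nucleophile is minor”. Its figure at 20 min stands 0.50 points below this reckoning, and its summer 1.1 points below.

Maple gives 74.0% at 20 min. Noon adds 26 points, dawn adds 5.8 points, and winter and summer end at 78.6% and 78.6%. The forecast stands on each question.

    acid set free + free base ⇌ salt of the base, settled at all times (K = 2.20 × 10⁵ /M, ΔH = −6.00 kJ/mol)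
    protic impurity + free base → quenched reagent (k = 0.0240 /M/s, Ea = 76.0 kJ/mol)
    nucleophile + acid set free ⇌ protonated nucleophile, settled at all times (K = 210 /M, ΔH = 25.0 kJ/mol)
    electrophile + nucleophile → acid set free + product (k = 0.0260 /M/s, Ea = 47.0 kJ/mol)
    (constants at 50 °C)

What maple lacks of full conversion at 20 min goes mainly to the falling nucleophile: the run with its level held reaches 99.3% against 74.0%, and that gap is 97% of what is missing. Dawn's 5.8 points stays inside the 6 points between Y and maple.

In the neighbour charged with 0.040 M of nucleophile, Y becomes 20.0%. That flask computes to 19.9% at 20 min, with 80% of its electrophile still there.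

The earlier runs and the new flask were computed from invented constants; the scatter is artificial.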